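The numbers in the tables were generated by integration with constants of no real substance, noise included.

- The highest J reading stays level across the two charges of X, 8.3% in dusk and 8.3% in spring, so what needs watching in this flask, whose run so far is dusk, is how fast J goes after the top.

all flasks: D 0.50 mM

| charge | X | remark | time |
|---|---|---|---|
| dusk | 0.75 mM | the very flask that is asked about, followed so far |  |
| spring | 0.50 mM | run made earlier |  |
| flask | 0.750 mM |  | 40 min |

| dusk: time / min | dusk: J / % | spring: time / min | spring: J / % |
|---|---|---|---|
| 0.417 | 2.9 | 0.417 | 2.1 |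
| 0.833 | 6.1 | 1.00 | 6.7 |
| 1.33 | 8.3 | 2.00 | 8.3 |
| 2.50 | 8.1 | 4.00 | 4.1 |
| 4.00 | 4.7 | 8.00 | 0 |
| 6.00 | 1.6 | 20.0 | 0 |
| 12.0 | 0.1 | 40.0 | 0 |

(scatter of a reading: 0.3 percentage points)

1. time, not beyond 40 min, at which the flask holds most J
2. the amount of J, in percent of the D charged, at that time
3. the first time at which J reaches 2.6%, in the same percent, in min



- From 4.00 min to 6.00 min the dusk run keeps a fraction 0.340 of its J; the logarithm of that fraction left, taken positive and per minute, reads 0.539 /min, the tail constant (an apparent first-order rate constant).
- That is a half-time of 1.29 min, and it carries the 6.00 min reading to 0.0631% at 12.0 min, where dusk reads 0.1%.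
- So J in this flask is to be taken near the top, between the readings at 1.33 min and 2.50 min, and not left waiting.
- At 0.417 min dusk reads 2.9%, and with a scatter of 0.3 percentage points this reckoning holds the crossing of 2.6% close to that time, on either side of it.
- The forecast gives 9.2% at 1.9 min, and 0.37 min for the crossing: “The dusk run is the flask itself, so I read it directly rather than scaling from spring.”

    D → Z (k = 0.0360 /s)
    Z → J (k = 0.00360 /s)
    Z → Q (k = 0.00750 /s)
    X + Q → G (k = 26.0 /M/s)
    G ⇌ L (K = 0.500, k = 0.00530 /s)
    J → E (k = 0.0170 /s)

The flask peaks at 8.73% at 1.77 min and crosses 2.6% at 0.441 min, later than the forecast's 0.37 min. At that best time Z still holds 41.2% of the D charged. From the 5.22% of J in the flask at 3.55 min, the tail constant leaves 0.770% at 7.10 min, and the flask holds 0.699%. In spring, the same constant carries the reading of 4.1% at 4.00 min to a reckoned 0.475% at 8.00 min, and the reading there is 0%, with a scatter of 0.3 points.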